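**Plan**

1. Numbering (target): C1 ester carbon, C2 (Me), ring carbons C3–C6 with O2 on C3 and O1 on C6, chain C7–C14 (C9 ketone, C10 methylidene, C14 carbinol).
2. Cuts, last to first: C10=CH2 (Horner–Wadsworth–Emmons with formaldehyde), C9–C10 (phosphonate plus Weinreb amide), C7=C8 (Wittig), ring bond O1–C6, C3–O2 (peroxide for triflate), C2–C3 (aldol); C3 to C7 come from geranyl acetate.
3. Enabling feature: in the only ring, the 1,2-dioxane, the quaternary peroxide carbon C6 lies beside C7, which can carry an oxygen because it is later trimmed to an aldehyde; O1–C6 can therefore be made by a C3 hydroperoxide opening a C6–C7 epoxide at C6.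
4. Forward order: C3 aldehyde → aldol (C2–C3) → C3 peroxide → C6–C7 epoxide → dioxane closure → C7 aldehyde → C8–C9 → C10–C14 chain → C1 ester → C10 methylidene.
5. Stereochemistry: C2 and C3 from an auxiliary-controlled syn-aldol, C3 then inverted in the peroxide substitution; C6 from a Sharpless epoxide, by inversion in the ring closure.

Key step: step 11

Remark: C8′ denotes the allylic CH2O carbon of geranyl acetate; it is excised in step 12, and C8 and C9 of the target come from the Wittig reagent.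
Remark: hydroperoxide 11 is not sold and is made in step 6; compounds 26 to 29 are mixtures of the two epimers at the phosphorus-bearing carbon C10, which becomes sp2 in step 20.

**Route**

Step 1
Reactants: 1 geranyl acetate
Product: 2 (2E)-5-(3,3-dimethyloxiran-2-yl)-3-methylpent-2-en-1-yl acetate (racemic)
Conditions: mCPBA (1.0 equiv), CH2Cl2, 0 °C
Reagents that add atoms: 3-chloroperoxybenzoic acid, O=C(OO)c1cccc(Cl)c1
Why: Prilezhaev epoxidation should select the electron-rich distal trisubstituted alkene because the other alkene is deactivated by the allylic acetate; the new stereocentre is racemic and is destroyed in step 2.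

Step 2
Reactants: 2 (2E)-5-(3,3-dimethyloxiran-2-yl)-3-methylpent-2-en-1-yl acetate
Product: 4 (2E)-3-methyl-6-oxohex-2-en-1-yl acetate, via diol 3 (not isolated)
Conditions: H5IO6 (1.2 equiv), THF/H2O, 0 °C → rt
Reagents that add atoms: water, O (its oxygen is held in 3 and leaves again with acetone)
Why: Acid-mediated hydrolysis of the epoxide followed by Malaprade glycol cleavage with the same periodic acid should expel acetone and leave the C3 aldehyde without touching the allylic acetate.

Step 3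
Reactants: 5 (S)-4-benzyl-3-propionyloxazolidin-2-one; 4 (2E)-3-methyl-6-oxohex-2-en-1-yl acetate
Product: 7 (4S)-4-benzyl-3-[(2S,3R,6E)-8-acetoxy-3-hydroxy-2,6-dimethyloct-6-enoyl]-1,3-oxazolidin-2-one, via boron enolate 6 (not isolated)
Conditions: Bu2BOTf (1.1 equiv), iPr2NEt (1.2 equiv), CH2Cl2, 0 °C; then 4, −78 → 0 °C; pH 7 buffer, MeOH, 30% H2O2, 0 °C
Reagents that add atoms: dibutylboron trifluoromethanesulfonate, CCCCB(CCCC)OS(=O)(=O)C(F)(F)F (the Bu2B group is carried by 6 only)
Why: Evans syn-aldol reaction, in which the (Z)-boron enolate reacts through a closed Zimmerman–Traxler chair with one face shielded by the benzyl group of the (S)-auxiliary, should set C2 as S and C3 as R (syn), the carbinol configuration needed for the later inversion.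

Step 4
Reactants: 7 (4S)-4-benzyl-3-[(2S,3R,6E)-8-acetoxy-3-hydroxy-2,6-dimethyloct-6-enoyl]-1,3-oxazolidin-2-one
Product: 8 (2R,3R,6E)-2,6-dimethyloct-6-ene-1,3,8-triol
Conditions: LiBH4 (4 equiv), MeOH (4 equiv), THF, 0 °C → rt
Reagents that add atoms: none
Why: Hydride reduction with LiBH4 should cleave the activated imide carbonyl to the C1 alcohol and the recoverable auxiliary and reduce the acetate as well, so that both primary hydroxyls are freed together with C2 and C3 untouched.

Step 5
Reactants: 8 (2R,3R,6E)-2,6-dimethyloct-6-ene-1,3,8-triol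
Product: 9 (2R,3R,6E)-1,8-bis[(tert-butyldiphenylsilyl)oxy]-2,6-dimethyloct-6-en-3-ol
Conditions: TBDPSCl (2.1 equiv), imidazole (4 equiv), CH2Cl2, 0 °C
Reagents that add atoms: tert-butyl(chloro)diphenylsilane, CC(C)(C)[Si](Cl)(c1ccccc1)c1ccccc1
Why: Silylation with the bulky chlorosilane should be selective for the two primary hydroxyls over the secondary C3 hydroxyl next to the C2 branch, leaving only the alcohol that is to be inverted.

Step 6
Reactants: 10 2,3-dimethylbut-2-ene
Product: 11 2-methoxypropan-2-yl hydroperoxide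
Conditions: O3, MeOH/CH2Cl2, −78 °C; used as a solution
Reagents that add atoms: ozone, [O-][O+]=O; methanol, CO
Why: Ozonolysis in methanol should give the α-methoxy hydroperoxide by trapping of the carbonyl oxide (Criegee intermediate) with the solvent, providing a peroxide nucleophile whose ketal mask falls off later in mild acid.

Step 7
Reactants: 9 (2R,3R,6E)-1,8-bis[(tert-butyldiphenylsilyl)oxy]-2,6-dimethyloct-6-en-3-ol; 11 2-methoxypropan-2-yl hydroperoxide
Product: 14 (2R,3S,6E)-1,8-bis[(tert-butyldiphenylsilyl)oxy]-3-[(2-methoxypropan-2-yl)peroxy]-2,6-dimethyloct-6-ene, via triflate 12 (not isolated), via potassium peroxide 13 (not isolated)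
Conditions: Tf2O (1.2 equiv), 2,6-lutidine (1.5 equiv), CH2Cl2, −78 °C; then cannulated into 11 (3.3 equiv)/KOtBu (3.0 equiv), THF, −78 → 0 °C
Reagents that add atoms: trifluoromethanesulfonic anhydride, O=S(=O)(OS(=O)(=O)C(F)(F)F)C(F)(F)F (triflyl group in 12 only); potassium tert-butoxide, CC(C)(C)[O-].[K+] (potassium in 13 only)
Why: SN2 alkylation of a hydroperoxide, in which the strongly nucleophilic but weakly basic peroxide anion displaces the C3 triflate with inversion, should turn the 3R alcohol into the 3S peroxide anti to the C2 methyl; C1 is kept at the alcohol level so that no acidic α-hydrogen invites β-elimination.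

Step 8
Reactants: 14 (2R,3S,6E)-1,8-bis[(tert-butyldiphenylsilyl)oxy]-3-[(2-methoxypropan-2-yl)peroxy]-2,6-dimethyloct-6-ene
Product: 15 (2R,3S,6E)-3-[(2-methoxypropan-2-yl)peroxy]-2,6-dimethyloct-6-ene-1,8-diol
Conditions: TBAF (2.5 equiv), THF, 0 °C → rt
Reagents that add atoms: none
Why: Fluoride-mediated desilylation should free both primary hydroxyls, since dialkyl peroxyketals are stable to fluoride and to base.

Step 9
Reactants: 15 (2R,3S,6E)-3-[(2-methoxypropan-2-yl)peroxy]-2,6-dimethyloct-6-ene-1,8-diol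
Product: 16 (2R,3S,6S,7S)-6,7-epoxy-3-[(2-methoxypropan-2-yl)peroxy]-2,6-dimethyloctane-1,8-diol
Conditions: Ti(OiPr)4 (0.2 equiv), L-(+)-diethyl tartrate (0.24 equiv), tBuOOH (2 equiv), 4 Å molecular sieves, CH2Cl2, −20 °C; alkaline brine work-up without reducing salts
Reagents that add atoms: tert-butyl hydroperoxide, CC(C)(C)OO
Why: Sharpless asymmetric epoxidation of this geraniol-type allylic alcohol with the L-(+)-tartrate catalyst should deliver oxygen under reagent control to the same face as in geraniol itself, setting C6 and C7 both S, while the peroxyketal has no O–H with which to bind titanium and the remote C1 hydroxyl is only a spectator.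

Step 10
Reactants: 16 (2R,3S,6S,7S)-6,7-epoxy-3-[(2-methoxypropan-2-yl)peroxy]-2,6-dimethyloctane-1,8-diol
Product: 17 (2R,3S,6S,7S)-6,7-epoxy-3-hydroperoxy-2,6-dimethyloctane-1,8-diol
Conditions: AcOH/THF/H2O (4:2:1), 0 °C → rt; NaHCO3 work-up, used at once
Reagents that add atoms: none
Why: Acid-catalysed hydrolysis of the very labile acetone-derived peroxyketal should free the hydroperoxide under conditions too mild for solvent to open the epoxide, and any ring closure that already begins gives 18 and does no harm.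

Step 11
Reactants: 17 (2R,3S,6S,7S)-6,7-epoxy-3-hydroperoxy-2,6-dimethyloctane-1,8-diol
Product: 18 (2R)-2-[(3S,6R)-6-[(1S)-1,2-dihydroxyethyl]-6-methyl-1,2-dioxan-3-yl]propan-1-ol
Conditions: (1S)-(+)-10-camphorsulfonic acid (0.1 equiv), CH2Cl2 (0.01 M), 0 °C → rt
Reagents that add atoms: none
Why: The acid protonates the epoxide oxygen and the terminal oxygen of the C3 hydroperoxide attacks C6 from the side opposite the breaking C6–O bond in a borderline SN2 process, which forms O1–C6. The closest known reaction type is the acid-catalysed cyclisation of epoxy hydroperoxides to 1,2-dioxanes and 1,2-dioxolanes. The 1,2-dioxane closes in the 6-exo-tet mode, the breaking C6–O bond lying outside the new ring. The only new stereocentre, quaternary C6, is controlled by the epoxide configuration through inversion (6S epoxide carbon to 6R peroxide carbon), while C7 keeps its oxygen with retention and C2 and C3 are not touched. The step needs attack at C6 and not at C7 and it needs clean inversion: the positive charge of the trisubstituted epoxide sits on tertiary C6 (C7 is further deactivated by the neighbouring CH2OH), six-ring closure at C6 is geometrically preferred to a seven-membered 1,2-dioxepane, and the tethered α-effect nucleophile should capture C6 before a free cation can planarise. The two primary hydroxyls should not compete, since they could only form a four- or a seven-membered ether.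

Step 12
Reactants: 18 (2R)-2-[(3S,6R)-6-[(1S)-1,2-dihydroxyethyl]-6-methyl-1,2-dioxan-3-yl]propan-1-ol
Product: 19 (3R,6S)-6-[(2R)-1-hydroxypropan-2-yl]-3-methyl-1,2-dioxane-3-carbaldehyde
Conditions: NaIO4 (1.5 equiv), THF/H2O, 0 °C
Reagents that add atoms: none
Why: Malaprade cleavage of the vicinal diol should remove C8′ as formaldehyde and expose C7 as a non-enolisable aldehyde, the isolated C1 hydroxyl and the peroxide being inert to periodate.

Step 13
Reactants: 19 (3R,6S)-6-[(2R)-1-hydroxypropan-2-yl]-3-methyl-1,2-dioxane-3-carbaldehyde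
Product: 20 (2E)-3-[(3R,6S)-6-[(2R)-1-hydroxypropan-2-yl]-3-methyl-1,2-dioxan-3-yl]-N-methoxy-N-methylprop-2-enamide
Conditions: Ph3P=CHC(O)N(OMe)Me (1.5 equiv), CH2Cl2, rt → 40 °C
Reagents that add atoms: N-methoxy-N-methyl-2-(triphenyl-λ5-phosphanylidene)acetamide, CON(C)C(=O)C=P(c1ccccc1)(c1ccccc1)c1ccccc1
Why: Wittig olefination with the amide-stabilised ylide runs under neutral conditions that the peroxide and the free hydroxyl tolerate and should give the E-enamide, whose geometry no longer matters after step 14.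

Step 14
Reactants: 20 (2E)-3-[(3R,6S)-6-[(2R)-1-hydroxypropan-2-yl]-3-methyl-1,2-dioxan-3-yl]-N-methoxy-N-methylprop-2-enamide
Product: 21 3-[(3R,6S)-6-[(2R)-1-hydroxypropan-2-yl]-3-methyl-1,2-dioxan-3-yl]-N-methoxy-N-methylpropanamide
Conditions: KO2CN=NCO2K (excess, in portions), AcOH, MeOH, 0 °C → rt
Reagents that add atoms: none
Why: Diimide reduction, a concerted syn transfer of two hydrogens from HN=NH, should saturate C7=C8 without cleaving the O–O bond, which catalytic hydrogenation would not spare.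

Step 15
Reactants: 22 ethyl 5-bromopentanoate
Product: 23 ethyl 5-(diethoxyphosphoryl)pentanoate
Conditions: P(OEt)3 (1.5 equiv), neat, 150 °C, EtBr distilled off
Reagents that add atoms: triethyl phosphite, CCOP(OCC)OCC
Why: Michaelis–Arbuzov reaction of the primary bromide should form the C–P bond while the ethyl ester stays inert.

Step 16
Reactants: 23 ethyl 5-(diethoxyphosphoryl)pentanoate
Product: 24 diethyl (5-hydroxy-5-methylhexyl)phosphonate
Conditions: MeMgBr (2.5 equiv), THF, 0 °C → rt; aq. NH4Cl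
Reagents that add atoms: methylmagnesium bromide, C[Mg]Br
Why: Double Grignard addition to the ester should build the C14 tertiary alcohol, the ester being far more electrophilic toward MeMgBr than the phosphonate P–OEt groups.

Step 17
Reactants: 21 3-[(3R,6S)-6-[(2R)-1-hydroxypropan-2-yl]-3-methyl-1,2-dioxan-3-yl]-N-methoxy-N-methylpropanamide; 24 diethyl (5-hydroxy-5-methylhexyl)phosphonate
Product: 26 diethyl {8-hydroxy-1-[(3R,6S)-6-[(2R)-1-hydroxypropan-2-yl]-3-methyl-1,2-dioxan-3-yl]-8-methyl-3-oxononan-4-yl}phosphonate (both C10 epimers), via dilithio phosphonate 25 (not isolated)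
Conditions: 24 (3.2 equiv), n-BuLi (6.4 equiv), THF, −78 °C; then 21, −78 → −40 °C; aq. NH4Cl
Reagents that add atoms: n-butyllithium, [Li]CCCC (lithium in 25 only)
Why: Acylation of an α-lithiated phosphonate by a Weinreb amide should stop at the ketone because the chelated tetrahedral adduct survives until work-up; one equivalent of carbanion is spent on the C1 hydroxyl, no ester is present to compete, no acidic hydrogen lies β to the peroxide, and the new phosphorus-bearing centre forms as an inconsequential mixture.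

Step 18
Reactants: 26 diethyl {8-hydroxy-1-[(3R,6S)-6-[(2R)-1-hydroxypropan-2-yl]-3-methyl-1,2-dioxan-3-yl]-8-methyl-3-oxononan-4-yl}phosphonate
Product: 28 (2S)-2-[(3S,6R)-6-[4-(diethoxyphosphoryl)-8-hydroxy-8-methyl-3-oxononyl]-6-methyl-1,2-dioxan-3-yl]propanoic acid, via aldehyde 27 (not isolated)
Conditions: TEMPO (0.2 equiv), PhI(OAc)2 (2.5 equiv), MeCN/H2O (1:1), 0 °C → rt
Reagents that add atoms: water, O
Why: Nitroxyl-catalysed oxidation should take the primary C1 alcohol through the aldehyde hydrate to the acid, while the tertiary alcohol cannot be oxidised, the peroxide is inert and C2 keeps its configuration in the weakly acidic medium.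

Step 19
Reactants: 28 (2S)-2-[(3S,6R)-6-[4-(diethoxyphosphoryl)-8-hydroxy-8-methyl-3-oxononyl]-6-methyl-1,2-dioxan-3-yl]propanoic acid
Product: 29 methyl (2S)-2-[(3S,6R)-6-[4-(diethoxyphosphoryl)-8-hydroxy-8-methyl-3-oxononyl]-6-methyl-1,2-dioxan-3-yl]propanoate
Conditions: TMSCHN2 (1.3 equiv), toluene/MeOH (3:1), 0 °C
Reagents that add atoms: trimethylsilyldiazomethane, C[Si](C)(C)C=[N+]=[N-]
Why: O-Methylation of the carboxylic acid with trimethylsilyldiazomethane in methanol is fast and essentially neutral, so neither the β-peroxy ester nor the β-ketophosphonate should be enolised.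

Step 20
Reactants: 29 methyl (2S)-2-[(3S,6R)-6-[4-(diethoxyphosphoryl)-8-hydroxy-8-methyl-3-oxononyl]-6-methyl-1,2-dioxan-3-yl]propanoate
Product: 30 aikupikoxide D, methyl (2S)-2-[(3S,6R)-6-(8-hydroxy-8-methyl-4-methylidene-3-oxononyl)-6-methyl-1,2-dioxan-3-yl]propanoate
Conditions: 37% aq. HCHO (10 equiv), K2CO3 (2 equiv), THF/H2O, 0 °C → rt
Reagents that add atoms: formaldehyde, C=O
Why: Horner–Wadsworth–Emmons methylenation, in which the carbonate-generated anion of the α-substituted β-ketophosphonate adds to formaldehyde and loses diethyl phosphate, should place the methylidene regiospecifically at C10, the ester α-hydrogen being far too weakly acidic for K2CO3.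

**Compound list**

1 | geranyl acetate | CC(C)=CCC/C(C)=C/COC(C)=O | starting material
2 | (2E)-5-(3,3-dimethyloxiran-2-yl)-3-methylpent-2-en-1-yl acetate (racemic) | CC(=O)OC/C=C(C)/CCC1OC1(C)C | intermediate
3 | (2E)-6,7-dihydroxy-3,7-dimethyloct-2-en-1-yl acetate (racemic, not isolated) | CC(=O)OC/C=C(C)/CCC(O)C(C)(C)O | intermediate
4 | (2E)-3-methyl-6-oxohex-2-en-1-yl acetate | CC(=O)OC/C=C(C)/CCC=O | intermediate
5 | (S)-4-benzyl-3-propionyloxazolidin-2-one | CCC(=O)N1[C@@H](Cc2ccccc2)COC1=O | starting material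
6 | (4S)-4-benzyl-3-[(1Z)-1-[(dibutylboranyl)oxy]prop-1-en-1-yl]-1,3-oxazolidin-2-one (not isolated) | C/C=C(\OB(CCCC)CCCC)N1[C@@H](Cc2ccccc2)COC1=O | intermediate
7 | (4S)-4-benzyl-3-[(2S,3R,6E)-8-acetoxy-3-hydroxy-2,6-dimethyloct-6-enoyl]-1,3-oxazolidin-2-one | CC(=O)OC/C=C(C)/CC[C@@H](O)[C@H](C)C(=O)N1[C@@H](Cc2ccccc2)COC1=O | intermediate
8 | (2R,3R,6E)-2,6-dimethyloct-6-ene-1,3,8-triol | OC/C=C(C)/CC[C@@H](O)[C@H](C)CO | intermediate
9 | (2R,3R,6E)-1,8-bis[(tert-butyldiphenylsilyl)oxy]-2,6-dimethyloct-6-en-3-ol | CC(C)(C)[Si](c1ccccc1)(c1ccccc1)OC/C=C(C)/CC[C@@H](O)[C@H](C)CO[Si](c1ccccc1)(c1ccccc1)C(C)(C)C | intermediate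
10 | 2,3-dimethylbut-2-ene | CC(C)=C(C)C | starting material
11 | 2-methoxypropan-2-yl hydroperoxide | COC(C)(C)OO | intermediate
12 | (2R,3R,6E)-1,8-bis[(tert-butyldiphenylsilyl)oxy]-2,6-dimethyloct-6-en-3-yl trifluoromethanesulfonate (not isolated) | CC(C)(C)[Si](c1ccccc1)(c1ccccc1)OC/C=C(C)/CC[C@@H](OS(=O)(=O)C(F)(F)F)[C@H](C)CO[Si](c1ccccc1)(c1ccccc1)C(C)(C)C | intermediate
13 | potassium 2-methoxypropane-2-peroxolate (not isolated) | COC(C)(C)O[O-].[K+] | intermediate
14 | (2R,3S,6E)-1,8-bis[(tert-butyldiphenylsilyl)oxy]-3-[(2-methoxypropan-2-yl)peroxy]-2,6-dimethyloct-6-ene | CC(C)(C)[Si](c1ccccc1)(c1ccccc1)OC/C=C(C)/CC[C@H](OOC(C)(C)OC)[C@H](C)CO[Si](c1ccccc1)(c1ccccc1)C(C)(C)C | intermediate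
15 | (2R,3S,6E)-3-[(2-methoxypropan-2-yl)peroxy]-2,6-dimethyloct-6-ene-1,8-diol | OC/C=C(C)/CC[C@H](OOC(C)(C)OC)[C@H](C)CO | intermediate
16 | (2R,3S,6S,7S)-6,7-epoxy-3-[(2-methoxypropan-2-yl)peroxy]-2,6-dimethyloctane-1,8-diol | OC[C@@H]1O[C@@]1(C)CC[C@H](OOC(C)(C)OC)[C@H](C)CO | intermediate
17 | (2R,3S,6S,7S)-6,7-epoxy-3-hydroperoxy-2,6-dimethyloctane-1,8-diol | OC[C@@H]1O[C@@]1(C)CC[C@H](OO)[C@H](C)CO | intermediate
18 | (2R)-2-[(3S,6R)-6-[(1S)-1,2-dihydroxyethyl]-6-methyl-1,2-dioxan-3-yl]propan-1-ol | OC[C@H](O)[C@@]1(C)CC[C@@H]([C@H](C)CO)OO1 | intermediate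
19 | (3R,6S)-6-[(2R)-1-hydroxypropan-2-yl]-3-methyl-1,2-dioxane-3-carbaldehyde | O=C[C@@]1(C)CC[C@@H]([C@H](C)CO)OO1 | intermediate
20 | (2E)-3-[(3R,6S)-6-[(2R)-1-hydroxypropan-2-yl]-3-methyl-1,2-dioxan-3-yl]-N-methoxy-N-methylprop-2-enamide | CON(C)C(=O)/C=C/[C@@]1(C)CC[C@@H]([C@H](C)CO)OO1 | intermediate
21 | 3-[(3R,6S)-6-[(2R)-1-hydroxypropan-2-yl]-3-methyl-1,2-dioxan-3-yl]-N-methoxy-N-methylpropanamide | CON(C)C(=O)CC[C@@]1(C)CC[C@@H]([C@H](C)CO)OO1 | intermediate
22 | ethyl 5-bromopentanoate | CCOC(=O)CCCCBr | starting material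
23 | ethyl 5-(diethoxyphosphoryl)pentanoate | CCOC(=O)CCCCP(=O)(OCC)OCC | intermediate
24 | diethyl (5-hydroxy-5-methylhexyl)phosphonate | CCOP(=O)(OCC)CCCCC(C)(C)O | intermediate
25 | lithium 6-(diethoxyphosphoryl)-6-lithio-2-methylhexan-2-olate (not isolated) | CCOP(=O)(OCC)C([Li])CCCC(C)(C)O[Li] | intermediate
26 | diethyl {8-hydroxy-1-[(3R,6S)-6-[(2R)-1-hydroxypropan-2-yl]-3-methyl-1,2-dioxan-3-yl]-8-methyl-3-oxononan-4-yl}phosphonate (both epimers at the P-bearing carbon) | CCOP(=O)(OCC)C(CCCC(C)(C)O)C(=O)CC[C@@]1(C)CC[C@@H]([C@H](C)CO)OO1 | intermediate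
27 | diethyl {8-hydroxy-8-methyl-1-[(3R,6S)-3-methyl-6-[(2S)-1-oxopropan-2-yl]-1,2-dioxan-3-yl]-3-oxononan-4-yl}phosphonate (not isolated) | CCOP(=O)(OCC)C(CCCC(C)(C)O)C(=O)CC[C@@]1(C)CC[C@@H]([C@H](C)C=O)OO1 | intermediate
28 | (2S)-2-[(3S,6R)-6-[4-(diethoxyphosphoryl)-8-hydroxy-8-methyl-3-oxononyl]-6-methyl-1,2-dioxan-3-yl]propanoic acid | CCOP(=O)(OCC)C(CCCC(C)(C)O)C(=O)CC[C@@]1(C)CC[C@@H]([C@H](C)C(=O)O)OO1 | intermediate
29 | methyl (2S)-2-[(3S,6R)-6-[4-(diethoxyphosphoryl)-8-hydroxy-8-methyl-3-oxononyl]-6-methyl-1,2-dioxan-3-yl]propanoate | CCOP(=O)(OCC)C(CCCC(C)(C)O)C(=O)CC[C@@]1(C)CC[C@@H]([C@H](C)C(=O)OC)OO1 | intermediate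
30 | aikupikoxide D, methyl (2S)-2-[(3S,6R)-6-(8-hydroxy-8-methyl-4-methylidene-3-oxononyl)-6-methyl-1,2-dioxan-3-yl]propanoate | C=C(CCCC(C)(C)O)C(=O)CC[C@@]1(C)CC[C@@H]([C@H](C)C(=O)OC)OO1 | target

**Step count**

Total: 20 steps. Longest linear sequence: 17 steps from geranyl acetate (steps 1–5, 7–14, 17–20); side branches are step 6 and steps 15–16.

**Steps most likely to fail**

Step 7. What may go wrong: E2 elimination or ionisation of the hindered secondary triflate outruns intermolecular substitution by the peroxide anion, so that the C3–O2 bond is not formed or is formed without clean inversion. Fallback, from 9 back to 18: the substitution at C3 is made intramolecular. Alcohol 9 is mesylated (MsCl, Et3N, CH2Cl2, 0 °C) to (2R,3R,6E)-1,8-bis[(tert-butyldiphenylsilyl)oxy]-2,6-dimethyloct-6-en-3-yl methanesulfonate F1. TBAF buffered with AcOH removes both silyl groups to give (2R,3R,6E)-1,8-dihydroxy-2,6-dimethyloct-6-en-3-yl methanesulfonate F2. Sharpless epoxidation under the conditions of step 9 should give (2R,3R,6S,7S)-6,7-epoxy-1,8-dihydroxy-2,6-dimethyloctan-3-yl methanesulfonate F3. Anhydrous ethereal H2O2 with catalytic H3PMo12O40 should open the epoxide at tertiary C6 with inversion to (2R,3R,6R,7S)-6-hydroperoxy-1,7,8-trihydroxy-2,6-dimethyloctan-3-yl methanesulfonate F4. KOtBu (1 equiv) in THF at 0 °C then lets the C6 hydroperoxide displace the C3 mesylate (6-exo-tet, inversion) to give 18. O1–C6 is still made by a peroxide oxygen opening the same Sharpless epoxide with inversion, so C6 and C3 come out as in the main route; the detour also bypasses steps 8 to 11.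

Step 17. What may go wrong: acylation of the amide is slowed by the neighbouring lithium alkoxide, so that the phosphonate carbanion instead attacks the O–O bond or removes the ring hydrogen at C3. Fallback, from 19 back to 28: the carbanion is offered an aldehyde, which should capture it within minutes at −78 °C. Aldehyde 19 is olefinated with (triphenyl-λ5-phosphanylidene)acetaldehyde (toluene, 60 °C) to (2E)-3-[(3R,6S)-6-[(2R)-1-hydroxypropan-2-yl]-3-methyl-1,2-dioxan-3-yl]prop-2-enal F5. Diimide reduction as in step 14 gives 3-[(3R,6S)-6-[(2R)-1-hydroxypropan-2-yl]-3-methyl-1,2-dioxan-3-yl]propanal F6. Addition of 25 (THF, −78 °C) gives diethyl {3,8-dihydroxy-1-[6-[(2R)-1-hydroxypropan-2-yl]-3-methyl-1,2-dioxan-3-yl]-8-methylnonan-4-yl}phosphonate (ring centres as in 21, mixture at the two new centres) F7. Dess–Martin periodinane oxidises the C9 carbinol to the ketone and the C1 carbinol to the aldehyde, giving 27, and NaClO2/NaH2PO4/2-methylbut-2-ene (Pinnick oxidation) gives 28.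

Step 20. What may go wrong: in aqueous carbonate the β-peroxy ester opens by retro-oxa-Michael reaction, or water or methanol adds to the newly formed enone. Fallback, from 26 back to 30: the methylenation is done before C1 is an ester. Treating 26 with aqueous HCHO/K2CO3 gives 8-hydroxy-1-[(3R,6S)-6-[(2R)-1-hydroxypropan-2-yl]-3-methyl-1,2-dioxan-3-yl]-8-methyl-4-methylidenenonan-3-one F8. TEMPO/PhI(OAc)2 in MeCN/H2O oxidises C1 through (2S)-2-[(3S,6R)-6-(8-hydroxy-8-methyl-4-methylidene-3-oxononyl)-6-methyl-1,2-dioxan-3-yl]propanal F9 to (2S)-2-[(3S,6R)-6-(8-hydroxy-8-methyl-4-methylidene-3-oxononyl)-6-methyl-1,2-dioxan-3-yl]propanoic acid F10. MeI/KHCO3 in DMF then gives 30, so the finished β-peroxy ester meets no base stronger than hydrogencarbonate.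

**Further compounds**

F1 | step 7 | (2R,3R,6E)-1,8-bis[(tert-butyldiphenylsilyl)oxy]-2,6-dimethyloct-6-en-3-yl methanesulfonate | CC(C)(C)[Si](c1ccccc1)(c1ccccc1)OC/C=C(C)/CC[C@@H](OS(C)(=O)=O)[C@H](C)CO[Si](c1ccccc1)(c1ccccc1)C(C)(C)C
F2 | step 7 | (2R,3R,6E)-1,8-dihydroxy-2,6-dimethyloct-6-en-3-yl methanesulfonate | OC/C=C(C)/CC[C@@H](OS(C)(=O)=O)[C@H](C)CO
F3 | step 7 | (2R,3R,6S,7S)-6,7-epoxy-1,8-dihydroxy-2,6-dimethyloctan-3-yl methanesulfonate | OC[C@@H]1O[C@@]1(C)CC[C@@H](OS(C)(=O)=O)[C@H](C)CO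
F4 | step 7 | (2R,3R,6R,7S)-6-hydroperoxy-1,7,8-trihydroxy-2,6-dimethyloctan-3-yl methanesulfonate | OC[C@H](O)[C@@](OO)(C)CC[C@@H](OS(C)(=O)=O)[C@H](C)CO
F5 | step 17 | (2E)-3-[(3R,6S)-6-[(2R)-1-hydroxypropan-2-yl]-3-methyl-1,2-dioxan-3-yl]prop-2-enal | O=C/C=C/[C@@]1(C)CC[C@@H]([C@H](C)CO)OO1
F6 | step 17 | 3-[(3R,6S)-6-[(2R)-1-hydroxypropan-2-yl]-3-methyl-1,2-dioxan-3-yl]propanal | O=CCC[C@@]1(C)CC[C@@H]([C@H](C)CO)OO1
F7 | step 17 | diethyl {3,8-dihydroxy-1-[6-[(2R)-1-hydroxypropan-2-yl]-3-methyl-1,2-dioxan-3-yl]-8-methylnonan-4-yl}phosphonate (ring centres as in 21) | CCOP(=O)(OCC)C(CCCC(C)(C)O)C(O)CC[C@@]1(C)CC[C@@H]([C@H](C)CO)OO1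
F8 | step 20 | 8-hydroxy-1-[(3R,6S)-6-[(2R)-1-hydroxypropan-2-yl]-3-methyl-1,2-dioxan-3-yl]-8-methyl-4-methylidenenonan-3-one | C=C(CCCC(C)(C)O)C(=O)CC[C@@]1(C)CC[C@@H]([C@H](C)CO)OO1
F9 | step 20 | (2S)-2-[(3S,6R)-6-(8-hydroxy-8-methyl-4-methylidene-3-oxononyl)-6-methyl-1,2-dioxan-3-yl]propanal | C=C(CCCC(C)(C)O)C(=O)CC[C@@]1(C)CC[C@@H]([C@H](C)C=O)OO1
F10 | step 20 | (2S)-2-[(3S,6R)-6-(8-hydroxy-8-methyl-4-methylidene-3-oxononyl)-6-methyl-1,2-dioxan-3-yl]propanoic acid | C=C(CCCC(C)(C)O)C(=O)CC[C@@]1(C)CC[C@@H]([C@H](C)C(=O)O)OO1
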